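**Retrosynthetic overview**
- Feature: ring A (C1–C6) is an enolised 2-acylcyclohexane-1,3,5-trione. Its only stereocentre, quaternary C3 (methyl, prenyl), lies para to the C6 carbonyl and is stereogenic only because C1 carries hexanoyl and C5 the CH2 bridge.
- Last disconnection: the C5–CH2–aryl bridge, made by aminomethylation of ring A monomer 18 and capture of the derived methylene trione by ring B ketone 21 (two steps from phloroglucinol).
- Before that: hexanoyl goes onto C1 of a 1,3-dione whose other flank holds the C4 oxygen as a phenylthio enol ether. The dione comes from the epoxide of the enone flank, the thio-enone from desaturation, thiol addition and oxidation of the saturated flank.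
- Prenyl comes from the formyl group by two Wittig reactions. The ring A carbocycle (bonds C2–C3 and C4–C5) comes from an enantioselective Diels–Alder reaction of aminosiloxydiene 2 with methacrolein 1.
- Ring order: ring A is built first (step 1), ring B is taken ready-made from phloroglucinol, and the two are joined in the last step.

Key step: step 1

Assumption 1: the (4R,5R)-diol catalyst is taken to expose the aldehyde face that leads to (S)-4; if the sense is the opposite, its (4S,5S)-antipode is used and nothing else changes.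
Assumption 2: enolisable di- and tricarbonyl compounds are drawn as one tautomer, and diastereomer mixtures at epoxide and sulfur-bearing carbons are carried on because those centres later become sp2.

**Step 1**
Reactants: 1 methacrolein; 2 (E)-1-(dimethylamino)-3-(tert-butyldimethylsilyloxy)buta-1,3-diene
Product: 4 (S)-1-methyl-4-oxocyclohex-2-ene-1-carbaldehyde, via aminosiloxy cycloadduct 3 (not isolated)
Conditions: (4R,5R)-2,2-dimethyl-α,α,α′,α′-tetra(1-naphthyl)-1,3-dioxolane-4,5-dimethanol (20 mol %), toluene, −80 °C; then AcCl, CH2Cl2, −78 °C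
Reagents that add atoms: none
Why: The diol hydrogen-bonds to the formyl oxygen of 1, lowering its LUMO while a naphthyl wall covers one enantioface, and diene 2 adds in a concerted, asynchronous, suprafacial [4+2] cycloaddition in which its CH2 terminus bonds to the β-carbon of 1 (future C4–C5) and its amino-bearing carbon to the α-carbon (future C2–C3). The closest known reaction type is the catalytic enantioselective Diels–Alder reaction of 1-amino-3-siloxydienes with α-substituted acroleins under chiral-diol hydrogen-bond catalysis. Ring A is closed as a six-membered carbocycle by this intermolecular cycloaddition, endo with respect to the formyl group. The quaternary centre (future C3) is set by catalyst control, since the diol pocket leaves only one face of the bound aldehyde open. The ortho-type regiochemistry is substrate-inherent (the amino and siloxy donors make the diene CH2 terminus the most nucleophilic site), so the only selectivity that rests on the catalyst is the enantioface. Acetyl chloride then acylates the amine, which leaves with the push of the silyl enol ether, and chloride takes the silyl group, giving enone 4 with the quaternary centre untouched.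

**Step 2**
Reactants: 4 (S)-1-methyl-4-oxocyclohex-2-ene-1-carbaldehyde
Product: 5 (S)-4-(2-methoxyethenyl)-4-methylcyclohex-2-en-1-one (E/Z mixture)
Conditions: (methoxymethyl)triphenylphosphonium chloride, KN(SiMe3)2, THF, −78 °C, then 4, −78 → −20 °C
Reagents that add atoms: (methoxymethyl)triphenylphosphonium chloride, COC[P+](c1ccccc1)(c1ccccc1)c1ccccc1.[Cl-]
Why: Wittig methoxymethylenation; at low temperature the unstabilised ylide should add to the aldehyde much faster than to the conjugated ketone, so only the formyl group is converted.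

**Step 3**
Reactants: 5 (S)-4-(2-methoxyethenyl)-4-methylcyclohex-2-en-1-one
Product: 6 (R)-2-(1-methyl-4-oxocyclohex-2-en-1-yl)acetaldehyde
Conditions: 2 M aqueous HCl, THF, rt
Reagents that add atoms: water, O
Why: Acid hydrolysis of the enol ether (oxocarbenium ion, hemiacetal, loss of methanol) should unveil the one-carbon-homologated aldehyde; no stereocentre is formed or touched.

**Step 4**
Reactants: 6 (R)-2-(1-methyl-4-oxocyclohex-2-en-1-yl)acetaldehyde
Product: 7 (R)-4-methyl-4-(3-methylbut-2-en-1-yl)cyclohex-2-en-1-one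
Conditions: isopropyltriphenylphosphonium iodide, n-BuLi, THF, 0 °C; then 6, −78 → 0 °C
Reagents that add atoms: isopropyltriphenylphosphonium iodide, CC(C)[P+](c1ccccc1)(c1ccccc1)c1ccccc1.[I-]
Why: Wittig olefination with the isopropylidene ylide, again aldehyde-selective at low temperature, should complete the prenyl chain.

**Step 5**
Reactants: 7 (R)-4-methyl-4-(3-methylbut-2-en-1-yl)cyclohex-2-en-1-one
Product: 8 (5R)-5-methyl-5-(3-methylbut-2-en-1-yl)-7-oxabicyclo[4.1.0]heptan-2-one (both cis-epoxide diastereomers)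
Conditions: 30 % aqueous H2O2, NaOH (0.2 equiv), MeOH, 0 °C
Reagents that add atoms: hydrogen peroxide, OO
Why: Weitz–Scheffer nucleophilic epoxidation attacks only the electron-poor enone bond and not the prenyl alkene; the epoxide configuration is immaterial.

**Step 6**
Reactants: 8 (5R)-5-methyl-5-(3-methylbut-2-en-1-yl)-7-oxabicyclo[4.1.0]heptan-2-one
Product: 10 (5S)-5-methyl-5-(3-methylbut-2-en-1-yl)-7-oxabicyclo[4.1.0]hept-3-en-2-one, via lithium enolate 9 (not isolated)
Conditions: LiN(iPr)2, THF, −78 °C; then N-tert-butylbenzenesulfinimidoyl chloride, −78 °C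
Reagents that add atoms: none
Why: Mukaiyama dehydrogenation: only the CH2 flank can be enolised (the other α-carbon is an epoxide carbon), and the enolate is sulfenylated at carbon and loses the sulfenamide by syn-elimination to give the enone on the formerly saturated flank.

**Step 7**
Reactants: 10 (5S)-5-methyl-5-(3-methylbut-2-en-1-yl)-7-oxabicyclo[4.1.0]hept-3-en-2-one
Product: 11 (5R)-5-methyl-5-(3-methylbut-2-en-1-yl)-4-(phenylsulfanyl)-7-oxabicyclo[4.1.0]heptan-2-one (mixture at C4)
Conditions: PhSH (1.05 equiv), Et3N (10 mol %), CH2Cl2, −20 °C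
Reagents that add atoms: thiophenol, Sc1ccccc1
Why: Amine-catalysed thia-Michael addition of the soft thiolate to the enone β-carbon, expected to outrun opening of the epoxy ketone at low temperature; the new sulfur-bearing centre need not be controlled.

**Step 8**
Reactants: 11 (5R)-5-methyl-5-(3-methylbut-2-en-1-yl)-4-(phenylsulfanyl)-7-oxabicyclo[4.1.0]heptan-2-one
Product: 13 (5R)-5-methyl-5-(3-methylbut-2-en-1-yl)-4-(phenylsulfanyl)-7-oxabicyclo[4.1.0]hept-3-en-2-one, via α-chloro sulfide 12 (not isolated)
Conditions: N-chlorosuccinimide (1.0 equiv), solid NaHCO3, CH2Cl2, 0 °C → rt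
Reagents that add atoms: none
Why: Pummerer-type α-chlorination of the sulfide and loss of HCl toward the acidic ketone α-hydrogen (the known oxidation of β-arylthio ketones to β-arylthio enones) should give the vinylogous thioester, which holds the future C4 oxygen in masked, non-acidic form.

**Step 9**
Reactants: 13 (5R)-5-methyl-5-(3-methylbut-2-en-1-yl)-4-(phenylsulfanyl)-7-oxabicyclo[4.1.0]hept-3-en-2-one
Product: 14 (R)-4-methyl-4-(3-methylbut-2-en-1-yl)-5-(phenylsulfanyl)cyclohex-5-ene-1,3-dione
Conditions: Pd(PPh3)4 (5 mol %), 1,2-bis(diphenylphosphino)ethane (5 mol %), toluene, 80 °C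
Reagents that add atoms: none
Why: Isomerisation of an α,β-epoxy ketone to a β-diketone by zerovalent palladium (oxidative addition at the α C–O bond, β-hydride elimination from the alkoxide carbon, reductive elimination) should create the free 1,3-dione on the former enone flank only, so the two flanks stay different.

**Step 10**
Reactants: 14 (R)-4-methyl-4-(3-methylbut-2-en-1-yl)-5-(phenylsulfanyl)cyclohex-5-ene-1,3-dione; 15 hexanoyl chloride
Product: 17 (4R)-2-hexanoyl-3-hydroxy-4-methyl-4-(3-methylbut-2-en-1-yl)-5-(phenylsulfanyl)cyclohexa-2,5-dien-1-one, via enol hexanoate 16 (not isolated)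
Conditions: 15, Et3N, CH2Cl2, 0 °C; then 4-(dimethylamino)pyridine (20 mol %), MeCN, rt
Reagents that add atoms: none
Why: O-acylation followed by nucleophile-catalysed O-to-C acyl migration, the standard route to 2-acylcyclohexane-1,3-diones, should place hexanoyl on the only carbon between two free carbonyls (future C1).

**Step 11**
Reactants: 17 (4R)-2-hexanoyl-3-hydroxy-4-methyl-4-(3-methylbut-2-en-1-yl)-5-(phenylsulfanyl)cyclohexa-2,5-dien-1-one
Product: 18 (4S)-2-hexanoyl-3,5-dihydroxy-4-methyl-4-(3-methylbut-2-en-1-yl)cyclohexa-2,5-dien-1-one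
Conditions: LiOH (5 equiv), 1,4-dioxane/H2O, 80 °C; then 1 M HCl
Reagents that add atoms: lithium hydroxide, [Li+].[OH-]
Why: Addition–elimination of hydroxide at the β-carbon of the vinylogous thioester should expel thiophenolate and free the third enolised carbonyl; the prenyl group tolerates hot base, and the stereocentre is fixed because hexanoyl stays on one flank.

**Step 12**
Reactants: 19 phloroglucinol; 15 hexanoyl chloride
Product: 20 1-(2,4,6-trihydroxyphenyl)hexan-1-one
Conditions: AlCl3 (4 equiv), nitrobenzene, 0 → 60 °C; aqueous HCl work-up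
Reagents that add atoms: none
Why: Friedel–Crafts C-acylation of the very electron-rich arene; the new ketone deactivates the ring against a second acylation.

**Step 13**
Reactants: 20 1-(2,4,6-trihydroxyphenyl)hexan-1-one
Product: 21 1-(2,6-dihydroxy-4-methoxyphenyl)hexan-1-one
Conditions: Me2SO4 (1.0 equiv), K2CO3 (1.0 equiv), acetone, rt
Reagents that add atoms: dimethyl sulfate, COS(=O)(=O)OC
Why: Williamson methylation with one equivalent should go to the 4-hydroxyl, the only one not hydrogen-bonded to the ketone and the most acidic.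

**Step 14**
Reactants: 18 (4S)-2-hexanoyl-3,5-dihydroxy-4-methyl-4-(3-methylbut-2-en-1-yl)cyclohexa-2,5-dien-1-one; 21 1-(2,6-dihydroxy-4-methoxyphenyl)hexan-1-one
Product: 24 (4S)-2-hexanoyl-6-[(3-hexanoyl-2,4-dihydroxy-6-methoxyphenyl)methyl]-3,5-dihydroxy-4-methyl-4-(3-methylbut-2-en-1-yl)cyclohexa-2,5-dien-1-one, via Mannich base 22 (not isolated), via methylene trione 23 (not isolated)
Conditions: N,N-dimethylmethyleneiminium iodide (1.05 equiv), CH2Cl2, 0 °C → rt; then 21 (2 equiv), NaOAc (1.1 equiv), 1,4-dioxane, 80 °C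
Reagents that add atoms: N,N-dimethylmethyleneiminium iodide, C=[N+](C)C.[I-]
Why: Mannich aminomethylation of the single nucleophilic ring carbon of 18 (future C5), retro-Michael loss of dimethylamine to the methylene trione, and Friedel–Crafts-type Michael addition of ring B through one of its two equivalent free positions; forming the Mannich base before ring B is added should steer the reaction to the unsymmetrical product.

**Compound list**
1 | methacrolein | CC(=C)C=O | starting material
2 | (E)-1-(dimethylamino)-3-(tert-butyldimethylsilyloxy)buta-1,3-diene | CN(C)/C=C/C(=C)O[Si](C)(C)C(C)(C)C | starting material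
3 | (1S,2R)-4-(tert-butyldimethylsilyloxy)-2-(dimethylamino)-1-methylcyclohex-3-ene-1-carbaldehyde (endo cycloadduct) | CC(C)(C)[Si](C)(C)OC1=C[C@@H](N(C)C)[C@@](C)(C=O)CC1 | intermediate (not isolated)
4 | (S)-1-methyl-4-oxocyclohex-2-ene-1-carbaldehyde | O=C1C=C[C@@](C)(C=O)CC1 | intermediate
5 | (S)-4-(2-methoxyethenyl)-4-methylcyclohex-2-en-1-one, E/Z mixture | O=C1C=C[C@@](C)(C=COC)CC1 | intermediate
6 | (R)-2-(1-methyl-4-oxocyclohex-2-en-1-yl)acetaldehyde | O=C1C=C[C@@](C)(CC=O)CC1 | intermediate
7 | (R)-4-methyl-4-(3-methylbut-2-en-1-yl)cyclohex-2-en-1-one | O=C1C=C[C@@](C)(CC=C(C)C)CC1 | intermediate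
8 | (5R)-5-methyl-5-(3-methylbut-2-en-1-yl)-7-oxabicyclo[4.1.0]heptan-2-one, both cis-epoxides | O=C1C2OC2[C@@](C)(CC=C(C)C)CC1 | intermediate
9 | lithium (5S)-5-methyl-5-(3-methylbut-2-en-1-yl)-7-oxabicyclo[4.1.0]hept-2-en-2-olate | [Li]OC1=CC[C@](C)(CC=C(C)C)C2OC12 | intermediate (not isolated)
10 | (5S)-5-methyl-5-(3-methylbut-2-en-1-yl)-7-oxabicyclo[4.1.0]hept-3-en-2-one | O=C1C2OC2[C@@](C)(CC=C(C)C)C=C1 | intermediate
11 | (5R)-5-methyl-5-(3-methylbut-2-en-1-yl)-4-(phenylsulfanyl)-7-oxabicyclo[4.1.0]heptan-2-one, mixture at C4 | O=C1C2OC2[C@@](C)(CC=C(C)C)C(Sc3ccccc3)C1 | intermediate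
12 | (5R)-4-chloro-5-methyl-5-(3-methylbut-2-en-1-yl)-4-(phenylsulfanyl)-7-oxabicyclo[4.1.0]heptan-2-one | O=C1C2OC2[C@@](C)(CC=C(C)C)C(Cl)(Sc3ccccc3)C1 | intermediate (not isolated)
13 | (5R)-5-methyl-5-(3-methylbut-2-en-1-yl)-4-(phenylsulfanyl)-7-oxabicyclo[4.1.0]hept-3-en-2-one | O=C1C2OC2[C@@](C)(CC=C(C)C)C(Sc3ccccc3)=C1 | intermediate
14 | (R)-4-methyl-4-(3-methylbut-2-en-1-yl)-5-(phenylsulfanyl)cyclohex-5-ene-1,3-dione | O=C1CC(=O)[C@@](C)(CC=C(C)C)C(Sc2ccccc2)=C1 | intermediate
15 | hexanoyl chloride | CCCCCC(Cl)=O | starting material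
16 | (R)-4-methyl-4-(3-methylbut-2-en-1-yl)-3-oxo-5-(phenylsulfanyl)cyclohexa-1,5-dien-1-yl hexanoate | CCCCCC(=O)OC1=CC(=O)[C@@](C)(CC=C(C)C)C(Sc2ccccc2)=C1 | intermediate (not isolated)
17 | (4R)-2-hexanoyl-3-hydroxy-4-methyl-4-(3-methylbut-2-en-1-yl)-5-(phenylsulfanyl)cyclohexa-2,5-dien-1-one | CCCCCC(=O)C1=C(O)[C@@](C)(CC=C(C)C)C(Sc2ccccc2)=CC1=O | intermediate
18 | (4S)-2-hexanoyl-3,5-dihydroxy-4-methyl-4-(3-methylbut-2-en-1-yl)cyclohexa-2,5-dien-1-one | CCCCCC(=O)C1=C(O)[C@@](C)(CC=C(C)C)C(O)=CC1=O | intermediate
19 | phloroglucinol | Oc1cc(O)cc(O)c1 | starting material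
20 | 1-(2,4,6-trihydroxyphenyl)hexan-1-one | CCCCCC(=O)c1c(O)cc(O)cc1O | intermediate
21 | 1-(2,6-dihydroxy-4-methoxyphenyl)hexan-1-one | CCCCCC(=O)c1c(O)cc(OC)cc1O | intermediate
22 | (4S)-6-[(dimethylamino)methyl]-2-hexanoyl-3,5-dihydroxy-4-methyl-4-(3-methylbut-2-en-1-yl)cyclohexa-2,5-dien-1-one | CCCCCC(=O)C1=C(O)[C@@](C)(CC=C(C)C)C(O)=C(CN(C)C)C1=O | intermediate (not isolated)
23 | (4R)-2-hexanoyl-3-hydroxy-4-methyl-6-methylidene-4-(3-methylbut-2-en-1-yl)cyclohex-2-ene-1,5-dione | CCCCCC(=O)C1=C(O)[C@@](C)(CC=C(C)C)C(=O)C(=C)C1=O | intermediate (not isolated)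
24 | (4S)-2-hexanoyl-6-[(3-hexanoyl-2,4-dihydroxy-6-methoxyphenyl)methyl]-3,5-dihydroxy-4-methyl-4-(3-methylbut-2-en-1-yl)cyclohexa-2,5-dien-1-one (CNP0108719.1) | CCCCCC(=O)C1=C(O)[C@@](C)(CC=C(C)C)C(O)=C(Cc2c(OC)cc(O)c(C(=O)CCCCC)c2O)C1=O | target

**Step count**
Total: 14 steps. Longest linear sequence: 12 steps (steps 1–11, then 14); steps 12–13 form the ring B branch.

**Steps most likely to fail**

Step 7. The thiolate may open the α,β-epoxy ketone at its α-carbon in competition with conjugate addition, or the adduct may lose thiolate again by retro-Michael reaction during the chlorination. The fallback swaps the order in which the two flanks are handled, so that thiol and epoxide never meet in a Michael step; it sets out from 7 and comes back at 18. Thiophenol with catalytic Et3N adds to the plain enone 7 to give (4R)-4-methyl-4-(3-methylbut-2-en-1-yl)-3-(phenylsulfanyl)cyclohexan-1-one F1, and N-chlorosuccinimide turns it into the vinylogous thioester (R)-4-methyl-4-(3-methylbut-2-en-1-yl)-3-(phenylsulfanyl)cyclohex-2-en-1-one F2. Enolisation with LiN(iPr)2 and dehydrogenation with N-tert-butylbenzenesulfinimidoyl chloride give (S)-4-methyl-4-(3-methylbut-2-en-1-yl)-3-(phenylsulfanyl)cyclohexa-2,5-dien-1-one F3. tert-Butyl hydroperoxide with 1,8-diazabicyclo[5.4.0]undec-7-ene then epoxidises the unsubstituted enone bond only, giving (5S)-5-methyl-5-(3-methylbut-2-en-1-yl)-4-(phenylsulfanyl)-7-oxabicyclo[4.1.0]hept-3-en-2-one F4. Aqueous LiOH in THF at rt cleaves the thio-enone to (5S)-5-methyl-5-(3-methylbut-2-en-1-yl)-7-oxabicyclo[4.1.0]heptane-2,4-dione F5, which is C-acylated with 15 as in step 10 to give (5S)-3-hexanoyl-4-hydroxy-5-methyl-5-(3-methylbut-2-en-1-yl)-7-oxabicyclo[4.1.0]hept-3-en-2-one F6. Isomerisation with Pd(PPh3)4 and 1,2-bis(diphenylphosphino)ethane then gives 18. In this variant the epoxide, not the sulfur, marks the saturated flank, and hexanoyl still enters at the enone-derived flank.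

Step 14. Ring A units may self-condense through the methylene trione, ring B may be alkylated twice, or amine exchange may scramble the partners into symmetrical bis-products. The fallback reverses the roles so that ring B carries the aminomethyl group; it sets out from 21 and comes back at 24. A slight deficit of N,N-dimethylmethyleneiminium iodide converts 21 into 1-{3-[(dimethylamino)methyl]-2,6-dihydroxy-4-methoxyphenyl}hexan-1-one F8, which is purified and then heated with 18 in 1,4-dioxane. Loss of dimethylamine gives an ortho-quinone methide of ring B, which is captured by the only nucleophilic ring carbon of 18 to give 24.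

Step 11. Addition–elimination at the hindered thio-bearing carbon of an anionic trione may be slow, and retro-Claisen loss of the hexanoyl group may compete at the temperature needed. The fallback activates sulfur instead of forcing the hydrolysis; it sets out from 17 and comes back at 18. Hydrogen peroxide (1.1 equiv) in 1,1,1,3,3,3-hexafluoropropan-2-ol at rt oxidises the sulfide, not the prenyl alkene, to (4R)-2-hexanoyl-3-hydroxy-4-methyl-4-(3-methylbut-2-en-1-yl)-5-(phenylsulfinyl)cyclohexa-2,5-dien-1-one F7. Its sulfinyl group is then displaced by aqueous NaHCO3 in THF at rt to give 18.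

**Further compounds**
F1 | step 7 | (4R)-4-methyl-4-(3-methylbut-2-en-1-yl)-3-(phenylsulfanyl)cyclohexan-1-one, mixture at C3 | O=C1CC(Sc2ccccc2)[C@@](C)(CC=C(C)C)CC1
F2 | step 7 | (R)-4-methyl-4-(3-methylbut-2-en-1-yl)-3-(phenylsulfanyl)cyclohex-2-en-1-one | O=C1C=C(Sc2ccccc2)[C@@](C)(CC=C(C)C)CC1
F3 | step 7 | (S)-4-methyl-4-(3-methylbut-2-en-1-yl)-3-(phenylsulfanyl)cyclohexa-2,5-dien-1-one | O=C1C=C(Sc2ccccc2)[C@@](C)(CC=C(C)C)C=C1
F4 | step 7 | (5S)-5-methyl-5-(3-methylbut-2-en-1-yl)-4-(phenylsulfanyl)-7-oxabicyclo[4.1.0]hept-3-en-2-one, both cis-epoxides | O=C1C=C(Sc2ccccc2)[C@@](C)(CC=C(C)C)C2OC12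
F5 | step 7 | (5S)-5-methyl-5-(3-methylbut-2-en-1-yl)-7-oxabicyclo[4.1.0]heptane-2,4-dione | O=C1CC(=O)[C@@](C)(CC=C(C)C)C2OC12
F6 | step 7 | (5S)-3-hexanoyl-4-hydroxy-5-methyl-5-(3-methylbut-2-en-1-yl)-7-oxabicyclo[4.1.0]hept-3-en-2-one | CCCCCC(=O)C1=C(O)[C@@](C)(CC=C(C)C)C2OC2C1=O
F7 | step 11 | (4R)-2-hexanoyl-3-hydroxy-4-methyl-4-(3-methylbut-2-en-1-yl)-5-(phenylsulfinyl)cyclohexa-2,5-dien-1-one, both sulfur epimers | CCCCCC(=O)C1=C(O)[C@@](C)(CC=C(C)C)C(S(=O)c2ccccc2)=CC1=O
F8 | step 14 | 1-{3-[(dimethylamino)methyl]-2,6-dihydroxy-4-methoxyphenyl}hexan-1-one | CCCCCC(=O)c1c(O)cc(OC)c(CN(C)C)c1O
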